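**Plan**
Decalin locants follow the drimane convention: C4 carries the gem-dimethyl group, C5 is the ring-fusion CH, C8=C9 is the alkene, C10 is the methyl-bearing ring-fusion carbon, C11 is the benzylic CH2.
Retrosynthesis cuts, in order: the O–S bond (late sulfation of the one phenol kept distinct by protecting groups); C9–C11 (alkenyl triflate plus benzylboronate); the C3 carbonyl helper (Wolff–Kishner); then C1–C10 and C2–C3 of ring A together.
Enabling feature: C10 is allylic to C8=C9 and C1–C2 is a bare ethano unit next to C3. With oxygen on C3 and a temporary C3–C8 bond, C1=C2–C3(O–)–C8–C9=C10 is a 3-oxido-1,5-diene, i.e. ring B held inside a bicyclo[2.2.2]oct-5-en-2-one whose C3–C4 bridge spans C8 and C5.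
Forward: ring B comes from 2,6-dimethylcyclohexenone; a Mukaiyama–Michael addition makes C4–C5; a bridging Claisen makes the temporary C3–C8 bond; vinyl addition/anionic oxy-Cope brings in C1–C2, closes ring A and releases ring B with C8=C9 as an enol ether.
Stereochemistry: C5 from the chiral Lewis acid in step 1; C10 from C5 through the suprafacial [3,3] shift, which can only give the cis ring fusion (C10–CH3 and C5–H on the same face), as the target requires.

Key step: step 3

Remark: the target is drawn as the free aryl hydrogen sulfate; it is released by ion exchange in the last step and would in practice be stored as its sodium salt.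
Remark: enone 1 is used as the racemate (its C6 centre is planarised in step 2). The catalyst antipode used in step 1 is the one that gives the (S)-adduct.

**Step 1**
Reactants: 1 2,6-dimethylcyclohex-2-en-1-one; 2 [(1-methoxy-2-methylprop-1-en-1-yl)oxy]trimethylsilane
Product: 4 methyl 2-[(1S)-2,4-dimethyl-3-oxocyclohexyl]-2-methylpropanoate, via silyl enol ether 3 (not isolated)
Conditions: the appropriate enantiomer of 1-(2-methylphenyl)-3,3-diphenyltetrahydro-1H,3H-pyrrolo[1,2-c][1,3,2]oxazaborole·HN(SO2CF3)2 (20 mol %), Ph3P=O (25 mol %), toluene, −20 °C; then 1 M HCl, THF, 0 °C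
Reagents that add atoms: none
Why: Catalytic enantioselective Mukaiyama–Michael addition, in which the chiral oxazaborolidinium ion binds the enone carbonyl and shields one face of the β-carbon so that the ketene acetal sets C5 (and brings C4 with both methyls and C3); the two methyl-bearing α-carbons stay epimeric, which is harmless because one is planarised and the other is fixed by the bridge in step 2.

**Step 2**
Reactants: 4 methyl 2-[(1S)-2,4-dimethyl-3-oxocyclohexyl]-2-methylpropanoate
Product: 7 (1R,4S)-6-methoxy-1,3,3,5-tetramethylbicyclo[2.2.2]oct-5-en-2-one, via potassium ketone enolate 5 (not isolated), via potassium dione enolate 6 (not isolated)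
Conditions: KN(SiMe3)2 (2.3 equiv), THF, −78 → 40 °C; then DMPU, MeOTf, −78 → 0 °C
Reagents that add atoms: methyl trifluoromethanesulfonate, COS(=O)(=O)C(F)(F)F
Why: Intramolecular Claisen (Dieckmann-type) acylation in which the α′-enolate carbon (C8) attacks the ester (C3) across the ring through a boat, the resulting bicyclo[2.2.2]octane-2,6-dione being drained as its only possible enolate (O–C9=C10) and O-methylated by the hard electrophile; the bridgehead C8 can form only on the face of the C5 side chain, so its configuration follows from C5.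

**Step 3**
Reactants: 7 (1R,4S)-6-methoxy-1,3,3,5-tetramethylbicyclo[2.2.2]oct-5-en-2-one
Product: 10 (4aS,8aS)-5-methoxy-1,1,4a,6-tetramethyl-3,4,4a,7,8,8a-hexahydronaphthalen-2(1H)-one, via lithium vinyl alkoxide 8 (not isolated), via potassium enolate 9 (not isolated)
Conditions: CH2=CHLi (1.2 equiv), THF, −78 → 0 °C; then KOt-Bu, 18-crown-6, 0 → 40 °C; H2O quench
Reagents that add atoms: vinyllithium, [Li]C=C
Why: Vinyllithium should add to the only carbonyl (C3, non-enolisable between two quaternary carbons) from the face of the enol-ether bridge, which has no syn hydrogens and whose methoxy oxygen can guide lithium; this forms C2–C3 and places the vinyl group over C9=C10, and exchange to the potassium alkoxide then triggers a charge-accelerated [3,3] shift in which C1 bonds to C10 while the temporary C3–C8 bond breaks, leaving the C2=C3 enolate and the C8=C9 enol ether. The closest known reaction type is the tandem 1,2-addition/anionic oxy-Cope rearrangement of bicyclo[2.2.2]oct-5-en-2-ones to cis-fused octalones. Ring A (C10–C1–C2–C3–C4–C5) is closed by this sigmatropic C1–C10 bond formation through the boat-like six-centre transition state that the bicycle enforces, while ring B is released from the bridged frame. The one new stereocentre, quaternary C10, is set by C5: C1 is tied through C2–C3–C4 to C5 and can reach only the face of C10 on which C4 sits, so the fusion must be cis. The step needs the vinyl group syn to the alkene bridge and a [3,3] rather than a [1,3] or fragmentation pathway; the open alkene face of the ketone and the rigid overlap of the diene termini should secure both.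

**Step 4**
Reactants: 10 (4aS,8aS)-5-methoxy-1,1,4a,6-tetramethyl-3,4,4a,7,8,8a-hexahydronaphthalen-2(1H)-one
Product: 13 (4aR,8aS)-2,5,5,8a-tetramethyloctahydronaphthalen-1(2H)-one, via hydrazone 11 (not isolated), via methyl enol ether 12 (not isolated)
Conditions: N2H4·H2O, KOH, diethylene glycol, 130 → 200 °C; then 2 M HCl, THF, 25 °C
Reagents that add atoms: water, O
Why: Wolff–Kishner reduction removes the C3 carbonyl helper while the base-stable methyl enol ether survives, and dilute acid then hydrolyses the enol ether to the C9 ketone (C8 epimers, of no consequence); neither ring-fusion centre is enolisable.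

**Step 5**
Reactants: 13 (4aR,8aS)-2,5,5,8a-tetramethyloctahydronaphthalen-1(2H)-one
Product: 14 (4aR,8aS)-2,5,5,8a-tetramethyl-3,4,4a,5,6,7,8,8a-octahydronaphthalen-1-yl trifluoromethanesulfonate
Conditions: KN(SiMe3)2, THF, −78 → 0 °C; PhNTf2, −78 → 25 °C
Reagents that add atoms: N-phenylbis(trifluoromethanesulfonimide), FC(F)(F)S(=O)(=O)N(c1ccccc1)S(=O)(=O)C(F)(F)F
Why: Enol triflate formation is regiospecific because the ketone can enolise only towards C8 (C10 is quaternary), which fixes the tetrasubstituted C8=C9 alkene.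

**Step 6**
Reactants: 15 3-bromo-4,5-dihydroxybenzaldehyde
Product: 16 4-(benzyloxy)-3-bromo-5-hydroxybenzaldehyde
Conditions: BnBr (1.05 equiv), NaHCO3, NaI (cat.), DMF, 40 °C
Reagents that add atoms: benzyl bromide, BrCc1ccccc1
Why: Regioselective Williamson etherification, since the hydroxyl para to the formyl group (and ortho to bromine) is the more acidic and the only one ionised by hydrogen carbonate; this marks the oxygen that will later carry the sulfate.

**Step 7**
Reactants: 16 4-(benzyloxy)-3-bromo-5-hydroxybenzaldehyde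
Product: 17 2-(benzyloxy)-3-bromo-5-(hydroxymethyl)phenol
Conditions: NaBH4, MeOH, 0 °C
Reagents that add atoms: none
Why: Borohydride reduction of the aryl aldehyde to the benzylic alcohol.

**Step 8**
Reactants: 17 2-(benzyloxy)-3-bromo-5-(hydroxymethyl)phenol
Product: 18 {[4-(benzyloxy)-3-bromo-5-(triisopropylsilyloxy)phenyl]methoxy}triisopropylsilane
Conditions: i-Pr3SiCl (2.4 equiv), imidazole, DMF, 25 °C
Reagents that add atoms: chlorotri(propan-2-yl)silane, CC(C)[Si](Cl)(C(C)C)C(C)C
Why: Imidazole-promoted silylation of the phenol and the primary alcohol gives ethers that are bulky enough not to migrate between the catechol oxygens and that survive aqueous base.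

**Step 9**
Reactants: 18 {[4-(benzyloxy)-3-bromo-5-(triisopropylsilyloxy)phenyl]methoxy}triisopropylsilane
Product: 21 2-{[2-(benzyloxy)-3-(triisopropylsilyloxy)-5-(triisopropylsilyloxymethyl)phenyl]methyl}-4,4,5,5-tetramethyl-1,3,2-dioxaborolane, via aryllithium 19 (not isolated), via boronate complex 20 (not isolated)
Conditions: n-BuLi, THF, −78 °C; then ClCH2B(pin), −78 → 25 °C
Reagents that add atoms: 2-(chloromethyl)-4,4,5,5-tetramethyl-1,3,2-dioxaborolane, ClCB1OC(C)(C)C(C)(C)O1
Why: Bromine–lithium exchange followed by Matteson homologation, in which the aryllithium adds to boron and the aryl group migrates to carbon with loss of chloride, giving the benzylic boronate that carries C11.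

**Step 10**
Reactants: 14 (4aR,8aS)-2,5,5,8a-tetramethyl-3,4,4a,5,6,7,8,8a-octahydronaphthalen-1-yl trifluoromethanesulfonate; 21 the benzylic pinacol boronate
Product: 22 benzyl 2-{[(4aR,8aS)-2,5,5,8a-tetramethyl-3,4,4a,5,6,7,8,8a-octahydronaphthalen-1-yl]methyl}-6-(triisopropylsilyloxy)-4-(triisopropylsilyloxymethyl)phenyl ether
Conditions: Pd(OAc)2 (5 mol %), 2-dicyclohexylphosphino-2′,6′-dimethoxybiphenyl (10 mol %), K3PO4, toluene/H2O, 80 °C
Reagents that add atoms: none
Why: Suzuki–Miyaura sp2–sp3 cross-coupling of the alkenyl triflate with the primary benzylboronate forms C9–C11; the benzyl group on palladium has no β-hydrogen, so the alkene stays at C8=C9.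

**Step 11**
Reactants: 22 the benzyl ether
Product: 23 2-{[(4aR,8aS)-2,5,5,8a-tetramethyl-3,4,4a,5,6,7,8,8a-octahydronaphthalen-1-yl]methyl}-6-(triisopropylsilyloxy)-4-(triisopropylsilyloxymethyl)phenol
Conditions: H2 (1 atm), Pd/C (10 wt % palladium on carbon), EtOAc, 25 °C
Reagents that add atoms: none
Why: Hydrogenolysis of the aryl benzyl ether under neutral conditions, to which the hindered tetrasubstituted alkene and the silyl ethers should be inert, frees only the phenol ortho to C11.

**Step 12**
Reactants: 23 the phenol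
Product: 24 2-{[(4aR,8aS)-2,5,5,8a-tetramethyl-3,4,4a,5,6,7,8,8a-octahydronaphthalen-1-yl]methyl}-6-(triisopropylsilyloxy)-4-(triisopropylsilyloxymethyl)phenyl hydrogen sulfate (handled as its pyridinium salt)
Conditions: SO3·pyridine (5 equiv), pyridine, 45 °C
Reagents that add atoms: sulfur trioxide–pyridine complex, [O-]S(=O)(=O)[n+]1ccccc1
Why: O-sulfation of the only free hydroxyl with the sulfur trioxide–amine complex; the weak base does not ionise the phenol enough to move the neighbouring silyl group.

**Step 13**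
Reactants: 24 the silyl-protected aryl sulfate
Product: 25 2-hydroxy-4-(hydroxymethyl)-6-{[(4aR,8aS)-2,5,5,8a-tetramethyl-3,4,4a,5,6,7,8,8a-octahydronaphthalen-1-yl]methyl}phenyl hydrogen sulfate (target)
Conditions: Et3N·3HF, THF, 40 °C; then Dowex 50W (H+ form), MeOH/H2O, 0 °C
Reagents that add atoms: none
Why: Fluoride cleavage of both silyl ethers under nearly neutral conditions leaves the aryl sulfate monoester intact, and ion exchange gives the acid form.

**Compound list**
1 | 2,6-dimethylcyclohex-2-en-1-one (racemic) | CC1CCC=C(C)C1=O | starting material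
2 | [(1-methoxy-2-methylprop-1-en-1-yl)oxy]trimethylsilane | COC(O[Si](C)(C)C)=C(C)C | starting material
3 | methyl 2-[(1S)-2,4-dimethyl-3-(trimethylsilyloxy)cyclohex-2-en-1-yl]-2-methylpropanoate (C4 epimers) | COC(=O)C(C)(C)[C@H]1CCC(C)C(O[Si](C)(C)C)=C1C | intermediate
4 | methyl 2-[(1S)-2,4-dimethyl-3-oxocyclohexyl]-2-methylpropanoate (epimers at ring C2 and C4) | COC(=O)C(C)(C)[C@H]1CCC(C)C(=O)C1C | intermediate
5 | potassium enolate of 4 on the side remote from the ester chain (α′-enolate) | [K+].COC(=O)C(C)(C)[C@H]1CCC(C)=C([O-])C1C | intermediate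
6 | potassium enolate of the bridged dione 1,3,3,5-tetramethylbicyclo[2.2.2]octane-2,6-dione (C5=C6 enolate, bridgeheads as in 7) | [K+].CC1(C)C(=O)[C@]2(C)CC[C@H]1C(C)=C2[O-] | intermediate
7 | (1R,4S)-6-methoxy-1,3,3,5-tetramethylbicyclo[2.2.2]oct-5-en-2-one | CC1(C)C(=O)[C@]2(C)CC[C@H]1C(C)=C2OC | intermediate
8 | lithium alkoxide of the tertiary vinyl carbinol from 7, vinyl group syn to the enol-ether bridge | [Li+].CC1(C)[C@@]([O-])(C=C)[C@]2(C)CC[C@H]1C(C)=C2OC | intermediate
9 | potassium enolate of 10 (enolate towards the ring CH2; cis ring fusion) | [K+].CC1=C(OC)[C@@]2(C)CC=C([O-])C(C)(C)[C@H]2CC1 | intermediate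
10 | (4aS,8aS)-5-methoxy-1,1,4a,6-tetramethyl-3,4,4a,7,8,8a-hexahydronaphthalen-2(1H)-one | CC1=C(OC)[C@@]2(C)CCC(=O)C(C)(C)[C@H]2CC1 | intermediate
11 | hydrazone of 10 | CC1=C(OC)[C@@]2(C)CCC(=NN)C(C)(C)[C@H]2CC1 | intermediate
12 | (4aR,8aS)-1-methoxy-2,5,5,8a-tetramethyl-3,4,4a,5,6,7,8,8a-octahydronaphthalene | CC1=C(OC)[C@@]2(C)CCCC(C)(C)[C@H]2CC1 | intermediate
13 | (4aR,8aS)-2,5,5,8a-tetramethyloctahydronaphthalen-1(2H)-one (C2 epimers, cis-fused) | CC1C(=O)[C@@]2(C)CCCC(C)(C)[C@H]2CC1 | intermediate
14 | (4aR,8aS)-2,5,5,8a-tetramethyl-3,4,4a,5,6,7,8,8a-octahydronaphthalen-1-yl trifluoromethanesulfonate | CC1=C(OS(=O)(=O)C(F)(F)F)[C@@]2(C)CCCC(C)(C)[C@H]2CC1 | intermediate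
15 | 3-bromo-4,5-dihydroxybenzaldehyde | O=Cc1cc(O)c(O)c(Br)c1 | starting material
16 | 4-(benzyloxy)-3-bromo-5-hydroxybenzaldehyde | O=Cc1cc(O)c(OCc2ccccc2)c(Br)c1 | intermediate
17 | 2-(benzyloxy)-3-bromo-5-(hydroxymethyl)phenol | OCc1cc(O)c(OCc2ccccc2)c(Br)c1 | intermediate
18 | {[4-(benzyloxy)-3-bromo-5-(triisopropylsilyloxy)phenyl]methoxy}triisopropylsilane | CC(C)[Si](OCc1cc(O[Si](C(C)C)(C(C)C)C(C)C)c(OCc2ccccc2)c(Br)c1)(C(C)C)C(C)C | intermediate
19 | aryllithium from 18 (lithium in place of bromine) | CC(C)[Si](OCc1cc(O[Si](C(C)C)(C(C)C)C(C)C)c(OCc2ccccc2)c([Li])c1)(C(C)C)C(C)C | intermediate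
20 | lithium aryl(chloromethyl) pinacol boronate complex | [Li+].CC(C)[Si](OCc1cc(O[Si](C(C)C)(C(C)C)C(C)C)c(OCc2ccccc2)c(c1)[B-]3(CCl)OC(C)(C)C(C)(C)O3)(C(C)C)C(C)C | intermediate
21 | 2-{[2-(benzyloxy)-3-(triisopropylsilyloxy)-5-(triisopropylsilyloxymethyl)phenyl]methyl}-4,4,5,5-tetramethyl-1,3,2-dioxaborolane | CC(C)[Si](OCc1cc(O[Si](C(C)C)(C(C)C)C(C)C)c(OCc2ccccc2)c(CB3OC(C)(C)C(C)(C)O3)c1)(C(C)C)C(C)C | intermediate
22 | benzyl 2-{[(4aR,8aS)-2,5,5,8a-tetramethyl-3,4,4a,5,6,7,8,8a-octahydronaphthalen-1-yl]methyl}-6-(triisopropylsilyloxy)-4-(triisopropylsilyloxymethyl)phenyl ether | CC1=C(Cc2cc(CO[Si](C(C)C)(C(C)C)C(C)C)cc(O[Si](C(C)C)(C(C)C)C(C)C)c2OCc3ccccc3)[C@@]4(C)CCCC(C)(C)[C@H]4CC1 | intermediate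
23 | 2-{[(4aR,8aS)-2,5,5,8a-tetramethyl-3,4,4a,5,6,7,8,8a-octahydronaphthalen-1-yl]methyl}-6-(triisopropylsilyloxy)-4-(triisopropylsilyloxymethyl)phenol | CC1=C(Cc2cc(CO[Si](C(C)C)(C(C)C)C(C)C)cc(O[Si](C(C)C)(C(C)C)C(C)C)c2O)[C@@]3(C)CCCC(C)(C)[C@H]3CC1 | intermediate
24 | 2-{[(4aR,8aS)-2,5,5,8a-tetramethyl-3,4,4a,5,6,7,8,8a-octahydronaphthalen-1-yl]methyl}-6-(triisopropylsilyloxy)-4-(triisopropylsilyloxymethyl)phenyl hydrogen sulfate | CC1=C(Cc2cc(CO[Si](C(C)C)(C(C)C)C(C)C)cc(O[Si](C(C)C)(C(C)C)C(C)C)c2OS(=O)(=O)O)[C@@]3(C)CCCC(C)(C)[C@H]3CC1 | intermediate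
25 | 2-hydroxy-4-(hydroxymethyl)-6-{[(4aR,8aS)-2,5,5,8a-tetramethyl-3,4,4a,5,6,7,8,8a-octahydronaphthalen-1-yl]methyl}phenyl hydrogen sulfate | CC1=C(Cc2cc(CO)cc(O)c2OS(=O)(=O)O)[C@@]2(C)CCCC(C)(C)[C@H]2CC1 | target

**Totals**
Total steps: 13. Longest linear sequence: 9 (steps 1–5 and 10–13); the arene branch (steps 6–9) is 4 steps.

**Steps most likely to fail, with fallbacks**

Step 3 (key step). The 1,2-addition to a carbonyl flanked by two quaternary carbons may be slow or reversible. Under the strongly dissociating potassium conditions the alkoxide may also cleave at C3–C8 without the concerted recombination, giving fragmentation or a [1,3] shift. The fallback separates the two events and makes the rearrangement neutral. It sets out from 7: the organocerium reagent from CH2=CHMgBr and CeCl3 (THF, −78 °C) should give, after aqueous work-up, the isolated tertiary vinyl carbinol F1. Silylation (Me3SiOTf, Et3N, CH2Cl2) should give its trimethylsilyl ether F2. A thermal, uncharged siloxy-Cope rearrangement (decalin, sealed tube, about 220 °C) should give the trimethylsilyl enol ether F3. Mild methanolysis (K2CO3, MeOH), which does not touch the methyl enol ether, returns the route at 10.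

Step 2. The tertiary enolate carbon may attack the neopentyl-type ester too slowly, so that O-acylation to an enol lactone and alkoxide-induced reopening dominate; C-methylation instead of O-methylation of the final enolate is a second risk. The fallback replaces the enolate Claisen by acid-promoted acylation of the ketone enol, the usual entry to bicyclo[2.2.2]octane-2,6-diones from 3-oxocyclohexylacetic acids. It sets out from 4: saponification (KOH, MeOH/H2O, reflux) should give 2-[(1S)-2,4-dimethyl-3-oxocyclohexyl]-2-methylpropanoic acid F4. Mixed-anhydride activation ((CF3CO)2O, CF3CO2H, CH2Cl2), chosen to avoid a free tertiary acylium ion, should close it to (1R,4S)-1,3,3,5-tetramethylbicyclo[2.2.2]octane-2,6-dione F5, isolated as the neutral dione. Separate enolisation and O-methylation (KN(SiMe3)2, DMPU, MeOTf) returns the route at 7.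

Step 1. Facial discrimination by the chiral Lewis acid may be poor on an enone that has no α-hydrogen, and the racemic C6 centre may cause a mismatched pairing, which would erode the enantiomeric purity of C5. The fallback moves the asymmetric step to an α-unsubstituted enone and adds the missing methyl afterwards. It sets out from 2: the (S)-enantiomer of the oxazaborolidinium catalyst with 6-methylcyclohex-2-en-1-one F6 should give, without acidic work-up, the silyl enol ether methyl 2-[(1S)-4-methyl-3-(trimethylsilyloxy)cyclohex-2-en-1-yl]-2-methylpropanoate F7. Fluoride-promoted regiospecific C-methylation of this enol ether (Bu4N[Ph3SiF2], MeI, THF) returns the route at 4.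

**Further compounds**
F1 | step 3 | tertiary vinyl carbinol from 7 (O–H form of alkoxide 8, vinyl syn to the enol-ether bridge) | CC1(C)[C@@](O)(C=C)[C@]2(C)CC[C@H]1C(C)=C2OC
F2 | step 3 | trimethylsilyl ether of F1 | CC1(C)[C@@](O[Si](C)(C)C)(C=C)[C@]2(C)CC[C@H]1C(C)=C2OC
F3 | step 3 | trimethylsilyl enol ether of 10 | CC1=C(OC)[C@@]2(C)CC=C(O[Si](C)(C)C)C(C)(C)[C@H]2CC1
F4 | step 2 | 2-[(1S)-2,4-dimethyl-3-oxocyclohexyl]-2-methylpropanoic acid | OC(=O)C(C)(C)[C@H]1CCC(C)C(=O)C1C
F5 | step 2 | (1R,4S)-1,3,3,5-tetramethylbicyclo[2.2.2]octane-2,6-dione (C5 epimers) | CC1(C)C(=O)[C@]2(C)CC[C@H]1C(C)C2=O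
F6 | step 1 | 6-methylcyclohex-2-en-1-one (racemic, purchased) | CC1CCC=CC1=O
F7 | step 1 | methyl 2-[(1S)-4-methyl-3-(trimethylsilyloxy)cyclohex-2-en-1-yl]-2-methylpropanoate | COC(=O)C(C)(C)[C@H]1CCC(C)C(O[Si](C)(C)C)=C1
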